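**The count.** Count how often the substrate halves late in a run, and use that count to close the books on the new flask.

| setting | spring | winter | autumn | flask |
|---|---|---|---|---|
| substrate | 0.034 M | 0.075 M | 0.050 M | 0.050 M |
| coupling partner | 0.055 M | 0.055 M | 0.055 M | 0.0550 M |
| precatalyst | 1.2 mM | 1.2 mM | 2.4 mM | 1.2 mM |
| remark | run made earlier | run made earlier | run made earlier |  |
| time |  |  |  | 25 h |

| run | time / h | target / % | substrate / % |
|---|---|---|---|
| spring | 4.00 | 6.7 | 93.1 |
| spring | 8.00 | 22.3 | 77.7 |
| spring | 10.0 | 31.0 | 67.9 |
| spring | 15.0 | 52.6 | 45.7 |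
| spring | 20.0 | 69.6 | 29.9 |
| spring | 25.0 | 82.0 | 18.0 |
| winter | 1.33 | 1.0 | 99.6 |
| winter | 4.00 | 3.1 | 95.2 |
| winter | 8.00 | 14.7 | 84.9 |
| winter | 10.0 | 20.8 | 78.5 |
| winter | 15.0 | 36.6 | 61.4 |
| winter | 20.0 | 53.4 | 46.4 |
| winter | 25.0 | 67.1 | 31.6 |
| autumn | 5.00 | 16.5 | 82.6 |
| autumn | 10.0 | 47.8 | 50.1 |
| autumn | 15.0 | 75.7 | 24.3 |
| autumn | 20.0 | 91.4 | 8.8 |
| autumn | 25.0 | 97.2 | 2.9 |

(scatter of a reading: 0.5 percentage points)

- on the list of suspects stand: coupling partner + catalyst intermediate A -> catalyst intermediate B; catalyst intermediate C -> catalyst intermediate D; substrate + free catalyst -> catalyst intermediate A; precatalyst -> free catalyst; catalyst intermediate D -> free catalyst + target; catalyst intermediate B -> by-product + catalyst intermediate C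

- amount of target in percent of the substrate charged, at 5.0 h, 12 h and 25 h

**Tail half-life.** Spring's last two readings give 6.83 h for the tail half-life, the time in which [substrate] halves late in a run. This is a reading and carries the scatter. Spring's first two readings give a longer 15.3 h, so we count late in the run. Winter's last two readings give 9.02 h.

**The ledger.** In the flask, substrate is the limiting reagent, 0.050 M against 0.0550 M of coupling partner. By the suspect steps, each mole of substrate at 25 h is still substrate, held on the catalyst, or target.

*Substrate.* The flask's charge lies 39.0% of the way from spring to winter. Interpolating on that share, we take 36.3% left at 20.0 h and a tail half-life of 7.68 h. The remaining 0.651 of a halving leaves 23.1%.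

*Catalyst.* This entry cannot exceed the catalyst charge, 2.40% of the substrate charged.

*Target.* Target closes the books, so we reckon 74.5% to 76.9% at 25 h.

**The forecast.** The forecast holds that “The rate tracks precatalyst loading” and gives 7.5%, 33% and 73% at 5.0 h, 12 h and 25 h. Its last figure lies below our range.

**The result.** The flask gives 8.24%, 33.9% and 76.5%, so the forecast held within its margin.

    coupling partner + catalyst intermediate A → catalyst intermediate B (k = 16000 M⁻¹ h⁻¹)
    catalyst intermediate C → catalyst intermediate D (k = 44.0 h⁻¹)
    substrate + free catalyst → catalyst intermediate A (k = 110 M⁻¹ h⁻¹)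
    precatalyst → free catalyst (k = 0.160 h⁻¹)
    catalyst intermediate D → free catalyst + target (k = 9.70 h⁻¹)
    catalyst intermediate B → by-product + catalyst intermediate C (k = 8.80 h⁻¹)

**Counted on.** At 25.0 h the flask holds 22.9% of its substrate. From there to 250 h is 29.3 of the tail half-lives of 7.68 h interpolated for the flask, and the flask then holds 0%. Autumn, with the flask's substrate charge but 2.4 mM of precatalyst, gets the flask's tail half-life scaled to 3.84 h. From its 8.8% at 20.0 h, that gives 3.57% at 25.0 h, where autumn's reading stands at 2.9%.

The readings were computed with constants of no real substance; noise was put on by code.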